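The route rests on cutting the C3 formyl carbon and the C2 hydroxyl oxygen from ring A of the depside in one retrosynthetic move, leaving a C2–C3 aryne and N,N-dimethylformamide. The key step exploits that in ring A the C2 OH and C3 CHO are ortho neighbours lying between the C1 ester carbonyl and the C4 oxygen: fluoride unmasks the aryne on the finished depside, DMF adds across it, and hydrolysis delivers both groups at once. The precursor is the ring B aryl ester of a 4-benzyloxy-5,6-dimethylbenzoic acid carrying triflate at C2 and trimethylsilyl at C3, assembled from two resorcinol-derived halves by a TFAA depside coupling.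

Key step: step 11

Remark: ring A is the acyl ring, numbered from the carbon bearing the ester carbonyl; ring B is the aryloxy ring, numbered from the carbon bearing CO2Me.
Remark: O4 of ring A is carried as a benzyl ether, because the doubly ortho-flanked depside ester is closed under acidic TFAA conditions that an acetal-type ether would not survive; it is removed by hydrogenolysis.
Remark: C1 of ring A is brought in by formylation and oxidation, since direct carboxylation of 4,5-dimethylresorcinol would be regiochemically ambiguous.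
Remark: ring B is built from methyl 2,4-dihydroxy-3,6-dimethylbenzoate, assumed to be commercially available, which already carries both oxygens and the ester in the right places.

Step 1
Reactants: 1 4,5-dimethylresorcinol; 2 N,N-dimethylformamide
Product: 4 2,4-dihydroxy-5,6-dimethylbenzaldehyde, via aryl iminium salt 3 (not isolated)
Conditions: POCl3, DMF, MeCN, 0 °C to rt; then H2O, 50 °C
Reagents that add atoms: N,N-dimethylformamide CN(C)C=O; water O
Why: Vilsmeier–Haack formylation should go to the ring carbon para to one hydroxyl and ortho to the other, because the bulky chloroiminium electrophile avoids the position between the two hydroxyls, and water then hydrolyses iminium salt 3 to the aldehyde.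

Step 2
Reactants: 4 2,4-dihydroxy-5,6-dimethylbenzaldehyde
Product: 5 4-(benzyloxy)-2-hydroxy-5,6-dimethylbenzaldehyde
Conditions: BnBr (1.05 equiv), K2CO3, acetone, reflux
Reagents that add atoms: benzyl bromide BrCc1ccccc1
Why: Williamson etherification should take place only at O4, since the C2 hydroxyl is held in a hydrogen bond to the formyl group and is far less nucleophilic.

Step 3
Reactants: 5 4-(benzyloxy)-2-hydroxy-5,6-dimethylbenzaldehyde
Product: 6 4-(benzyloxy)-3-bromo-2-hydroxy-5,6-dimethylbenzaldehyde
Conditions: NBS (1.0 equiv), MeCN, 0 °C, dark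
Reagents that add atoms: N-bromosuccinimide O=C1CCC(=O)N1Br
Why: Electrophilic aromatic bromination can only occur at C3, the single free position of the ring, which is ortho to both oxygens and therefore strongly activated.

Step 4
Reactants: 6 4-(benzyloxy)-3-bromo-2-hydroxy-5,6-dimethylbenzaldehyde
Product: 7 4-(benzyloxy)-3-bromo-2-hydroxy-5,6-dimethylbenzoic acid
Conditions: NaClO2, NaH2PO4, 2-methyl-2-butene, t-BuOH/THF/H2O, rt
Reagents that add atoms: sodium chlorite [Na+].[O-]Cl=O
Why: Pinnick oxidation converts hindered aromatic aldehydes cleanly to acids, and the fully substituted ring together with the alkene scavenger leaves no site for ring chlorination.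

Step 5
Reactants: 8 methyl 2,4-dihydroxy-3,6-dimethylbenzoate
Product: 10 methyl 5-formyl-2,4-dihydroxy-3,6-dimethylbenzoate, via chloro ether 9 (not isolated)
Conditions: Cl2CHOMe, TiCl4, CH2Cl2, 0 °C to rt; then aq. HCl
Reagents that add atoms: dichloromethyl methyl ether COC(Cl)Cl; water O
Why: Rieche formylation, directed by the titanium phenoxide, should substitute C5, the only unsubstituted ring carbon and one that is ortho and para to the two hydroxyls, and aqueous acid hydrolyses chloro ether 9 to the aldehyde.

Step 6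
Reactants: 10 methyl 5-formyl-2,4-dihydroxy-3,6-dimethylbenzoate
Product: 11 methyl 2,4-dihydroxy-3,5,6-trimethylbenzoate
Conditions: Et3SiH, TFA, rt
Reagents that add atoms: none
Why: Ionic hydrogenation with a silane in strong acid reduces electron-rich ortho-hydroxy benzaldehydes to methyl groups, while the ester and the phenols are inert to it.

Step 7
Reactants: 11 methyl 2,4-dihydroxy-3,5,6-trimethylbenzoate
Product: 13 methyl 4-(benzyloxy)-2-methoxy-3,5,6-trimethylbenzoate, via monobenzyl ether 12 (not isolated)
Conditions: BnBr (1.0 equiv), K2CO3, DMF, rt; then MeI, 50 °C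
Reagents that add atoms: benzyl bromide BrCc1ccccc1; iodomethane CI
Why: Two Williamson etherifications in sequence should differentiate the oxygens, because the more acidic, non-chelated C4 hydroxyl is benzylated first at room temperature and the ester-chelated C2 hydroxyl is methylated only under the more forcing second stage.

Step 8
Reactants: 13 methyl 4-(benzyloxy)-2-methoxy-3,5,6-trimethylbenzoate
Product: 14 methyl 4-hydroxy-2-methoxy-3,5,6-trimethylbenzoate
Conditions: H2 (1 atm), Pd/C, EtOAc, rt
Reagents that add atoms: none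
Why: Catalytic hydrogenolysis cleaves the benzyl aryl ether and leaves the methyl ether and methyl ester untouched.

Step 9
Reactants: 7 4-(benzyloxy)-3-bromo-2-hydroxy-5,6-dimethylbenzoic acid; 14 methyl 4-hydroxy-2-methoxy-3,5,6-trimethylbenzoate
Product: 16 3-methoxy-4-(methoxycarbonyl)-2,5,6-trimethylphenyl 4-(benzyloxy)-3-bromo-2-hydroxy-5,6-dimethylbenzoate, via mixed anhydride 15 (not isolated)
Conditions: TFAA, toluene, rt; then aq. NaHCO3
Reagents that add atoms: none
Why: TFAA-mediated depside esterification proceeds through mixed anhydride 15, which acylates with acylium character and so tolerates two ortho substituents on each partner, while the chelated C2 hydroxyl of the acid does not compete and any trifluoroacetate on it is lost in the work-up.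

Step 10
Reactants: 16 3-methoxy-4-(methoxycarbonyl)-2,5,6-trimethylphenyl 4-(benzyloxy)-3-bromo-2-hydroxy-5,6-dimethylbenzoate
Product: 19 3-methoxy-4-(methoxycarbonyl)-2,5,6-trimethylphenyl 4-(benzyloxy)-5,6-dimethyl-2-(trifluoromethylsulfonyloxy)-3-(trimethylsilyl)benzoate, via O-trimethylsilyl ether 17 (not isolated), via lithium phenoxide 18 (not isolated)
Conditions: HMDS, THF, 70 °C, then evaporation; n-BuLi, THF, −100 °C; then Tf2O, −100 to −78 °C
Reagents that add atoms: hexamethyldisilazane C[Si](C)(C)N[Si](C)(C)C; trifluoromethanesulfonic anhydride O=S(=O)(OS(=O)(=O)C(F)(F)F)C(F)(F)F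
Why: After O-silylation, Parham-type bromine–lithium exchange at −100 °C should outrun addition to the two doubly ortho-flanked esters, the C3 aryllithium undergoes a retro-Brook 1,3 silyl shift from O2 to carbon, and the resulting lithium phenoxide 18 is trapped as the triflate.

Step 11
Reactants: 19 3-methoxy-4-(methoxycarbonyl)-2,5,6-trimethylphenyl 4-(benzyloxy)-5,6-dimethyl-2-(trifluoromethylsulfonyloxy)-3-(trimethylsilyl)benzoate; 2 N,N-dimethylformamide
Product: 23 3-methoxy-4-(methoxycarbonyl)-2,5,6-trimethylphenyl 4-(benzyloxy)-3-formyl-2-hydroxy-5,6-dimethylbenzoate, via aryne 20 (not isolated), via benzoxetene 21 (not isolated), via iminium phenoxide 22 (not isolated)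
Conditions: CsF, DMF, rt; then H2O
Reagents that add atoms: N,N-dimethylformamide CN(C)C=O; water O
Why: Fluoride attacks silicon at C3 and the aryl anion expels the C2 triflate to give aryne 20; the carbonyl oxygen of DMF adds to C2, the C3 carbanion closes on the iminium carbon to benzoxetene 21, and this opens to the ortho-quinone methide, drawn as iminium phenoxide 22, which water hydrolyses to the C2 phenol and C3 aldehyde with loss of dimethylamine. The closest known reaction is the formal insertion of arynes generated from ortho-silylaryl triflates into the C=O bond of formamides, which gives salicylaldehydes after hydrolysis. No ring is closed in the product, since the four-membered oxetene is transient, and no stereocenter is formed. The step needs oxygen attack at C2 and not at C3: the C4 benzyloxy group withdraws through the sigma framework, which makes C2 the more linear and electrophilic aryne carbon and stabilises charge building at C3, whereas the C1 acyl group is bound through carbon, is twisted out of the ring plane by its two ortho neighbours, and should oppose this only weakly. Fluoride at room temperature under non-acidic conditions should leave the hindered depside ester and the methyl ester intact.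

Step 12
Reactants: 23 3-methoxy-4-(methoxycarbonyl)-2,5,6-trimethylphenyl 4-(benzyloxy)-3-formyl-2-hydroxy-5,6-dimethylbenzoate
Product: 24 3-methoxy-4-(methoxycarbonyl)-2,5,6-trimethylphenyl 3-formyl-2,4-dihydroxy-5,6-dimethylbenzoate (target)
Conditions: H2 (1 atm), Pd/C, EtOAc, rt
Reagents that add atoms: none
Why: Hydrogenolysis of the benzyl ether should be much faster than reduction of an aldehyde that ends up chelated between two phenols, so the reaction is stopped after uptake of one equivalent of hydrogen.

Compound list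
1 | 4,5-dimethylresorcinol (4,5-dimethylbenzene-1,3-diol) | Cc1cc(O)cc(O)c1C | starting material
2 | N,N-dimethylformamide | CN(C)C=O | starting material
3 | [(2,4-dihydroxy-5,6-dimethylphenyl)methylidene]dimethylammonium chloride | C[N+](C)=Cc1c(O)cc(O)c(C)c1C.[Cl-] | intermediate (not isolated)
4 | 2,4-dihydroxy-5,6-dimethylbenzaldehyde | O=Cc1c(O)cc(O)c(C)c1C | intermediate
5 | 4-(benzyloxy)-2-hydroxy-5,6-dimethylbenzaldehyde | O=Cc1c(O)cc(OCc2ccccc2)c(C)c1C | intermediate
6 | 4-(benzyloxy)-3-bromo-2-hydroxy-5,6-dimethylbenzaldehyde | O=Cc1c(O)c(Br)c(OCc2ccccc2)c(C)c1C | intermediate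
7 | 4-(benzyloxy)-3-bromo-2-hydroxy-5,6-dimethylbenzoic acid | OC(=O)c1c(O)c(Br)c(OCc2ccccc2)c(C)c1C | intermediate
8 | methyl 2,4-dihydroxy-3,6-dimethylbenzoate | COC(=O)c1c(O)c(C)c(O)cc1C | starting material
9 | methyl 5-[chloro(methoxy)methyl]-2,4-dihydroxy-3,6-dimethylbenzoate (racemic, titanium-bound in the flask) | COC(=O)c1c(O)c(C)c(O)c(C(Cl)OC)c1C | intermediate (not isolated)
10 | methyl 5-formyl-2,4-dihydroxy-3,6-dimethylbenzoate | COC(=O)c1c(O)c(C)c(O)c(C=O)c1C | intermediate
11 | methyl 2,4-dihydroxy-3,5,6-trimethylbenzoate | COC(=O)c1c(O)c(C)c(O)c(C)c1C | intermediate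
12 | methyl 4-(benzyloxy)-2-hydroxy-3,5,6-trimethylbenzoate | COC(=O)c1c(O)c(C)c(OCc2ccccc2)c(C)c1C | intermediate (not isolated)
13 | methyl 4-(benzyloxy)-2-methoxy-3,5,6-trimethylbenzoate | COC(=O)c1c(OC)c(C)c(OCc2ccccc2)c(C)c1C | intermediate
14 | methyl 4-hydroxy-2-methoxy-3,5,6-trimethylbenzoate | COC(=O)c1c(OC)c(C)c(O)c(C)c1C | intermediate
15 | 4-(benzyloxy)-3-bromo-2-hydroxy-5,6-dimethylbenzoic trifluoroacetic anhydride | O=C(OC(=O)C(F)(F)F)c1c(O)c(Br)c(OCc2ccccc2)c(C)c1C | intermediate (not isolated)
16 | 3-methoxy-4-(methoxycarbonyl)-2,5,6-trimethylphenyl 4-(benzyloxy)-3-bromo-2-hydroxy-5,6-dimethylbenzoate | COC(=O)c1c(C)c(C)c(OC(=O)c2c(C)c(C)c(OCc3ccccc3)c(Br)c2O)c(C)c1OC | intermediate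
17 | 3-methoxy-4-(methoxycarbonyl)-2,5,6-trimethylphenyl 4-(benzyloxy)-3-bromo-5,6-dimethyl-2-(trimethylsilyloxy)benzoate | COC(=O)c1c(C)c(C)c(OC(=O)c2c(C)c(C)c(OCc3ccccc3)c(Br)c2O[Si](C)(C)C)c(C)c1OC | intermediate (not isolated)
18 | lithium phenoxide of 3-methoxy-4-(methoxycarbonyl)-2,5,6-trimethylphenyl 4-(benzyloxy)-2-hydroxy-5,6-dimethyl-3-(trimethylsilyl)benzoate | COC(=O)c1c(C)c(C)c(OC(=O)c2c(C)c(C)c(OCc3ccccc3)c([Si](C)(C)C)c2[O-])c(C)c1OC.[Li+] | intermediate (not isolated)
19 | 3-methoxy-4-(methoxycarbonyl)-2,5,6-trimethylphenyl 4-(benzyloxy)-5,6-dimethyl-2-(trifluoromethylsulfonyloxy)-3-(trimethylsilyl)benzoate | COC(=O)c1c(C)c(C)c(OC(=O)c2c(C)c(C)c(OCc3ccccc3)c([Si](C)(C)C)c2OS(=O)(=O)C(F)(F)F)c(C)c1OC | intermediate (key step precursor)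
20 | 3-methoxy-4-(methoxycarbonyl)-2,5,6-trimethylphenyl 4-(benzyloxy)-2,3-didehydro-5,6-dimethylbenzoate (C2–C3 aryne of ring A) | COC(=O)c1c(C)c(C)c(OC(=O)C2=C(C)C(C)=C(OCc3ccccc3)C#C2)c(C)c1OC | intermediate (not isolated)
21 | ring A fused 2-(dimethylamino)-2H-benzoxete, oxygen on C2 and aminal carbon on C3 (racemic) | COC(=O)c1c(C)c(C)c(OC(=O)c2c(C)c(C)c(OCc3ccccc3)c4C(N(C)C)Oc24)c(C)c1OC | intermediate (not isolated)
22 | ring-opened ortho-quinone methide, drawn as the C3 dimethyliminiomethyl C2 phenoxide zwitterion | COC(=O)c1c(C)c(C)c(OC(=O)c2c(C)c(C)c(OCc3ccccc3)c(C=[N+](C)C)c2[O-])c(C)c1OC | intermediate (not isolated)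
23 | 3-methoxy-4-(methoxycarbonyl)-2,5,6-trimethylphenyl 4-(benzyloxy)-3-formyl-2-hydroxy-5,6-dimethylbenzoate | COC(=O)c1c(C)c(C)c(OC(=O)c2c(C)c(C)c(OCc3ccccc3)c(C=O)c2O)c(C)c1OC | intermediate (key step product)
24 | 3-methoxy-4-(methoxycarbonyl)-2,5,6-trimethylphenyl 3-formyl-2,4-dihydroxy-5,6-dimethylbenzoate | COC(=O)c1c(C)c(C)c(OC(=O)c2c(C)c(C)c(O)c(C=O)c2O)c(C)c1OC | target

Total step count: 12
Longest linear sequence: 8 steps (steps 1 to 4 and 9 to 12; the ring B branch, steps 5 to 8 and 9 to 12, is equally long)

Steps most likely to fail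

Step 11. The DMF oxygen may add at C3 instead of C2 if the pull of the C1 acyl group is underestimated. The aryne may also be captured by phenoxide that has already formed, or fluoride may remove the triflyl group without elimination. The fallback gives up the aryne and sets out from compound 16. Hydrogenation over Pd/C with Et3N in EtOAc/MeOH should remove both the benzyl group and the C3 bromine to give 3-methoxy-4-(methoxycarbonyl)-2,5,6-trimethylphenyl 2,4-dihydroxy-5,6-dimethylbenzoate F1. Rieche formylation of this (Cl2CHOMe, TiCl4, CH2Cl2, 0 °C, then aqueous acid) can only substitute C3 of ring A, the one unsubstituted aromatic carbon left in the molecule. The fallback comes back to the route at compound 24.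

Step 10. The organolithium may add to an ester carbonyl in competition with bromine–lithium exchange, silylation of the chelated C2 hydroxyl may stay incomplete, or triflation of the doubly flanked phenoxide may be slow. The fallback moves the sequence to a stage that carries no ester and sets out from compound 6.
- Acetalisation with ethylene glycol and TsOH in toluene, with azeotropic removal of water, should give 2-[4-(benzyloxy)-3-bromo-2-hydroxy-5,6-dimethylphenyl]-1,3-dioxolane F2.
- HMDS then gives its O-trimethylsilyl ether F3, and n-BuLi at −100 °C gives the C-silylated lithium phenoxide F4 by exchange and silyl shift.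
- Tf2O gives the silyl triflate dioxolane F5.
- Dilute aqueous HCl in THF releases 4-(benzyloxy)-5,6-dimethyl-2-(trifluoromethylsulfonyloxy)-3-(trimethylsilyl)benzaldehyde F6.
- Pinnick oxidation gives the corresponding benzoic acid F7, and oxalyl chloride with catalytic DMF gives the acid chloride F8.
- Acylation of phenol 14 with Et3N and DMAP in CH2Cl2 returns to the route at compound 19.

Step 9. Acylation of the hindered phenol may stall, or trifluoroacetylation of the phenol partner may consume it faster than the depside forms. The fallback replaces the acidic anhydride activation by a base-mediated acid chloride coupling and sets out from compound 7.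
- Acetic anhydride in pyridine, followed by aqueous work-up, should give 2-acetoxy-4-(benzyloxy)-3-bromo-5,6-dimethylbenzoic acid F9.
- Oxalyl chloride with catalytic DMF gives 2-acetoxy-4-(benzyloxy)-3-bromo-5,6-dimethylbenzoyl chloride F10.
- Acylation of phenol 14 with Et3N and DMAP in CH2Cl2 gives the O2-acetylated depside F11.
- Methanolysis of the unhindered aryl acetate with K2CO3 in MeOH at 0 °C, which the doubly ortho-flanked depside ester should survive, returns to the route at compound 16.

Further compounds
F1 | step 11 | 3-methoxy-4-(methoxycarbonyl)-2,5,6-trimethylphenyl 2,4-dihydroxy-5,6-dimethylbenzoate | COC(=O)c1c(C)c(C)c(OC(=O)c2c(C)c(C)c(O)cc2O)c(C)c1OC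
F2 | step 10 | 2-[4-(benzyloxy)-3-bromo-2-hydroxy-5,6-dimethylphenyl]-1,3-dioxolane | Oc1c(Br)c(OCc2ccccc2)c(C)c(C)c1C3OCCO3
F3 | step 10 | 2-[4-(benzyloxy)-3-bromo-5,6-dimethyl-2-(trimethylsilyloxy)phenyl]-1,3-dioxolane | C[Si](C)(C)Oc1c(Br)c(OCc2ccccc2)c(C)c(C)c1C3OCCO3
F4 | step 10 | lithium 3-(benzyloxy)-6-(1,3-dioxolan-2-yl)-4,5-dimethyl-2-(trimethylsilyl)phenoxide | [Li+].[O-]c1c([Si](C)(C)C)c(OCc2ccccc2)c(C)c(C)c1C3OCCO3
F5 | step 10 | 3-(benzyloxy)-6-(1,3-dioxolan-2-yl)-4,5-dimethyl-2-(trimethylsilyl)phenyl trifluoromethanesulfonate | FC(F)(F)S(=O)(=O)Oc1c([Si](C)(C)C)c(OCc2ccccc2)c(C)c(C)c1C3OCCO3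
F6 | step 10 | 4-(benzyloxy)-5,6-dimethyl-2-(trifluoromethylsulfonyloxy)-3-(trimethylsilyl)benzaldehyde | O=Cc1c(C)c(C)c(OCc2ccccc2)c([Si](C)(C)C)c1OS(=O)(=O)C(F)(F)F
F7 | step 10 | 4-(benzyloxy)-5,6-dimethyl-2-(trifluoromethylsulfonyloxy)-3-(trimethylsilyl)benzoic acid | OC(=O)c1c(C)c(C)c(OCc2ccccc2)c([Si](C)(C)C)c1OS(=O)(=O)C(F)(F)F
F8 | step 10 | 4-(benzyloxy)-5,6-dimethyl-2-(trifluoromethylsulfonyloxy)-3-(trimethylsilyl)benzoyl chloride | ClC(=O)c1c(C)c(C)c(OCc2ccccc2)c([Si](C)(C)C)c1OS(=O)(=O)C(F)(F)F
F9 | step 9 | 2-acetoxy-4-(benzyloxy)-3-bromo-5,6-dimethylbenzoic acid | CC(=O)Oc1c(Br)c(OCc2ccccc2)c(C)c(C)c1C(=O)O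
F10 | step 9 | 2-acetoxy-4-(benzyloxy)-3-bromo-5,6-dimethylbenzoyl chloride | CC(=O)Oc1c(Br)c(OCc2ccccc2)c(C)c(C)c1C(=O)Cl
F11 | step 9 | 3-methoxy-4-(methoxycarbonyl)-2,5,6-trimethylphenyl 2-acetoxy-4-(benzyloxy)-3-bromo-5,6-dimethylbenzoate | COC(=O)c1c(C)c(C)c(OC(=O)c2c(C)c(C)c(OCc3ccccc3)c(Br)c2OC(C)=O)c(C)c1OC
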